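A small charge of Q, 100 µM, meets 20 mM of D in this flask, so I ask first what the end state must be.

| flask | D | Q | remark | time |
|---|---|---|---|---|
| beta | 28 mM (fed, over 3.0 min) | 100 µM | run made earlier |  |
| theta | 44 mM (fed, over 3.0 min) | 100 µM | run made earlier |  |
| flask | 20 mM (fed, over 3.0 min) | 100 µM |  | 3.0 min |

| run | time / min | Z / % | D / % |
|---|---|---|---|
| beta | 0.667 | 0 | 26 |
| beta | 1.33 | 4 | 39 |
| beta | 2.00 | 15 | 52 |
| beta | 2.50 | 29 | 53 |
| beta | 3.00 | 44 | 57 |
| theta | 0.667 | 0 | 20 |
| theta | 1.33 | 4 | 41 |
| theta | 2.00 | 15 | 50 |
| theta | 2.50 | 33 | 55 |
| theta | 3.00 | 44 | 54 |

(scatter of a reading: 2 percentage points)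

- the average divides the monomer in chains by the number of chains begun, living and dead together
- the numbers in the tables scatter by 2 percentage points (one standard deviation)
- steps under discussion: D + G -> Z + G; D + Q -> G + Z
- the earlier runs do not show the number of chains; that part of a forecast is a guess
- percentages count the whole charge, also what has not yet gone in

- average number of monomer units in a chain (chains begun, living or dead) at 3.0 min
- part of the D that has reacted at 3.0 min

My measure is the charge ratio, 200 here, the D charged per Q charged. It is the chain length once each Q has begun one chain and each D lies in one. Before that end, the average length is the ratio times the part of D reacted, divided by the part of Q spent.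

For the part of D I use the runs. Beta reads 44% of Z at 3.00 min and theta reads 44%, though theta had 1.57 times the D, so I carry 44.0% over to this flask. For the part of Q I compare stretches. On average over the two runs, Z gains 13 percentage points after 2.50 min, which is less than the 16 points of the stretch before. With a scatter of 2 points on each reading, that gap is thin ground, and the runs do not show the number of chains, so it is a guess when I take the living ends G as nearly done increasing and the part of Q spent as close to one. That is my weakest link. The ratio then gives a length of 88.0, and I commit to that.

The forecast says 43%, a little below mine, and 150 for the length, above mine, with the words “Initiation is probably incomplete”.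

The flask gives 92.5 units and 38.4% reacted.

    D + G → Z + G, rate k1*[G]*[D] (k = 99.6 M⁻¹ s⁻¹)
    D + Q → G + Z (k = 1.24 M⁻¹ s⁻¹)

At 1.50 min this flask holds 0.0413 mM of G with 58.7% of its Q left, and the growth step has 13% of its turnover up to 3.00 min behind it. At 3.00 min, G stands at 0.0831 mM while 17% of the Q is still there, so the reforged link reads 83.1% spent, and the ratio gives about 92.4. The neighbour with 80 mM of D has a ratio of 800, 50.5% reacted and 0.24% of its Q left, which reckons to 405, and its chains average 405.

(The data were computed for substances that don't exist.)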